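## Analysis of the target

The target (C32H22O10) is a biflavone joined by a diaryl ether. Unit 1 is a 2-arylchromen-4-one made of benzo ring A, pyranone ring C and the 4-methoxyphenyl ring B, with 5-OH, 7-OMe and an aryloxy group on C8. Unit 2 is an apigenin made of benzo ring D, pyranone ring F and the para-phenylene ring E, whose C4' oxygen is the ether oxygen on C8 of unit 1.

There is no stereocentre, so the problem is one of regiochemistry and of telling oxygen functions apart. Five of the six positions of ring A are substituted, and the C8 oxygen sits between the 7-methoxy group and the ring oxygen, so the ether bond is hindered. Two methyl ethers must stay (C7 of unit 1, C4' of ring B), three phenols must end up free (two chelated 5-hydroxyls and the 7-hydroxyl of unit 2), and the two halves are chemically almost alike.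

The sensitive points are:
- the pyranone rings, which open in hot alkali;
- the 5-hydroxy-8-aryloxy pattern of unit 1, which can isomerise to the 6-aryloxy isomer in hot strong acid (Wessely–Moser);
- the electron-rich ring D, which is easily C-alkylated by benzyl cations.

The strategy rests on ring D. Its ring oxygen O1 sits on C8a and the carbonyl carbon C4 on the neighbouring C4a, with an oxygen on C5 flanking C4a, a hydrogen on C8 flanking C8a, and the C7 oxygen meta to both. This is the pattern left when a carboxylic acid adds across the triple bond of a 3,5-dialkoxybenzyne.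

## Retrosynthetic reasoning

**20 from 19 (three O–benzyl bonds).** The three phenols of target 20 are masked as benzyl ethers in 19 (C5 of unit 1, C5 and C7 of unit 2). The methyl ethers of 19 are those of the target, so the last step never has to pick one methyl ether out of three. The forward reaction is a single cold Lewis-acid debenzylation with a cation scavenger.

**19 from 18 (O1–C2 of ring F).** Cutting this bond leaves the ortho-hydroxyaryl ynone 18, which already holds every carbon of unit 2 at the right oxidation level, so the closure is an isomerisation. The forward step must close 6-endo onto the alkyne carbon bearing ring E and not 5-exo.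

**18 from 8 and 16 (C8a–O1 and C4a–C4 of ring D).** These two bonds sit on neighbouring ring carbons and have opposite polarity, which is what an aryne offers to a carboxylic acid. Acid 8 brings complete unit 1, ring E and the three carbons of ring F. Silyl triflate 16 brings ring D through aryne 17. The cut is made here because it joins the two halves at the last C–C bond and puts the carbonyl regiospecifically between the hydroxyl and one benzyloxy group. A Friedel–Crafts acylation of a phloroglucinol ether with a propiolic acid derivative would not give that control. The forward step needs oxygen to add to the right aryne terminus, and acyl transfer to beat protonation. For that, 8 may carry no acidic hydrogen other than the carboxyl, so C5–OH of unit 1 is benzylated.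

**16 from 9 via 10 and 14 (C–Si and O–S bonds).** The silicon must sit between the triflate oxygen and one benzyloxy group. A carbamate on the phenol oxygen of 9 directs lithiation to that carbon, and the same carbamate is then exchanged for the triflate.

**8 from 7, and 7 from 6 (C–CO2H bond, then alkyne from aldehyde).** The carboxyl carbon is added to the terminal alkyne 7 by carboxylation. The alkyne comes from aldehyde 6 by one-carbon homologation. The aldehyde is kept to this point because the same group activates ring E for the ether formation.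

**6 from 5, and 5 from 3 and 4 (O–benzyl bond, then the ring E C4'–O bond).** The ether is cut on the ring E side. Ring E can carry a para acceptor and act as the electrophile (4), while ring A is electron-rich and hindered and can only be the nucleophile (phenol 3). Of the two hydroxyls in 3, only the C8 hydroxyl is unchelated, so no protecting group is needed for the ether formation; the C5 hydroxyl is benzylated afterwards.

**3 from 1 (C8–O bond).** C8 is para to the C5 phenoxide of flavone 1, the position a persulfate oxidation attacks. The whole skeleton of unit 1 is thereby bought rather than built.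

## Alternatives that were turned down

**Alternative 1: ring A by cyclobutenone ring expansion.**
- Disconnection: C4a–C5 of ring A, back to the cyclobutenone A2 carrying a pyranone on its carbinol carbon.
- Forward key step: heating A2 in xylene opens the four-membered ring to a dienylketene; the ketene carbon closes onto C3 of the pyranone and tautomerisation gives the hydroquinone A1.
- For it: every oxygen of ring A is placed by the connectivity of A2, the step needs no reagent, and the two hydroxyls of A1 come out differentiated.
- Against it: A1 is the same compound as 3, which the chosen route reaches in one step from a purchasable flavone. A2 would need a pyranone metallated next to its ring oxygen, in the presence of its own carbonyl, added to one specific carbonyl of a squaric-acid-derived dione. The electrocyclisation must engage a vinylogous ester double bond rather than an arene. After A1 the ether, the alkyne and all of unit 2 are still to be made.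
- Comparison: Alternative 1 is probably stronger in material throughput and regiochemical certainty for ring A, since a persulfate oxidation rarely goes to full conversion. The chosen strategy offers a one-step entry to the same phenol and spends its constructive step on unit 2, where Alternative 1 contributes nothing.

**Alternative 2: two-directional bichalcone, double oxidative closure.**
- Disconnection: O1–C2 of rings C and F at once, back to the bichalcone A4.
- Forward key step: heating A4 with catalytic I2 in DMSO adds each ortho-phenol to its enone and dehydrogenates both flavanones, giving A3.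
- For it: every reaction is textbook chemistry, both pyranones close in one flask, and A3 differs from 19 only in the group on C5 of unit 1. On precedent for the key step this alternative is stronger than the aryne insertion.
- Against it: A4 needs a ring A acetophenone with hydroxyl, aryloxy and two methoxy groups in fixed order. That means phenol protection, oxidation of an aldehyde to a phenol, ether formation, deprotection, and an acylation that must choose the position ortho to the phenol over the one between the two methoxy groups. The central fragment is a methyl ketone and an aldehyde at once, so the two aldol condensations must be sequenced with protection. Hot I2/DMSO releases HI, which threatens benzyl ethers and the electron-rich rings. The end-game must cleave one methyl ether in the presence of two others.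
- Comparison: the count comes to roughly a dozen steps or more, against eleven here with a longest line of eight. The chosen route accepts one less precedented step in exchange for a shorter path and a regiochemistry fixed by the aryne.

**Alternative 3: ring E grown on the ether oxygen by cycloaddition.**
- Disconnection: C3'–C4' and C5'–C6' of ring E, back to the aryl ethynyl ether A6 and methyl coumalate A7.
- Forward key step: heating A6 with A7 gives a [4+2] adduct that loses CO2 and aromatises to the para-aryloxybenzoate A5.
- For it: the hindered diaryl ether is made without any C–O coupling and without relying on a di-ortho-substituted phenoxide; the polarisation of both partners should put the ester para to the ether oxygen. On that point it is stronger than an SNAr.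
- Against it: A6 takes several steps from the phenol and is thermally labile. The key step builds only the ether, which the chosen route makes in one SNAr step from 3 and 4. After A5, ring A still lacks its acyl carbon, neither pyranone exists, and the ester must be turned into an alkyne or ketone.
- Comparison: Alternative 3 buys independence from phenoxide hindrance at the price of a much longer route. The chosen strategy takes the hindered but well-precedented SNAr and puts the new bond formation where the molecule is harder, on ring D.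

Key step: step 9

Assumption: flavone 1 (apigenin 7,4'-dimethyl ether) and phenol 9 are taken as catalogue compounds; each is otherwise one step from apigenin (Me2SO4, K2CO3) or from phloroglucinol (BnBr, K2CO3).

## Route

**Step 1**
Reactants: 1 5-hydroxy-7-methoxy-2-(4-methoxyphenyl)-4H-chromen-4-one
Product: 3 5,8-dihydroxy-7-methoxy-2-(4-methoxyphenyl)-4H-chromen-4-one, via potassium 8-sulfate ester 2 (not isolated)
Conditions: K2S2O8, aq KOH, pyridine, 10–20 °C; then aq HCl, Na2SO3, 90 °C
Reagents that add atoms: potassium peroxodisulfate (K2S2O8), [K+].[K+].[O-]S(=O)(=O)OOS(=O)(=O)[O-]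
Why: Elbs persulfate oxidation; the C5 phenoxide attacks the peroxide oxygen through its para carbon C8, acid hydrolysis of the aryl sulfate frees the 8-hydroxyl, and unreacted 1 precipitates on acidification and can be recycled.

**Step 2**
Reactants: 3 5,8-dihydroxy-7-methoxy-2-(4-methoxyphenyl)-4H-chromen-4-one; 4 4-fluorobenzaldehyde
Product: 5 4-{[5-hydroxy-7-methoxy-2-(4-methoxyphenyl)-4-oxo-4H-chromen-8-yl]oxy}benzaldehyde
Conditions: K2CO3 (1.1 equiv), DMF, 90 °C, argon
Reagents that add atoms: none
Why: Nucleophilic aromatic substitution (SNAr); the 8-hydroxyl is the more acidic, unchelated phenol, its phenoxide displaces fluoride para to the formyl group, the hydrogen-bonded 5-hydroxyl stays out, and air is excluded because the hydroquinone anion oxidises easily.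

**Step 3**
Reactants: 5 4-{[5-hydroxy-7-methoxy-2-(4-methoxyphenyl)-4-oxo-4H-chromen-8-yl]oxy}benzaldehyde
Product: 6 4-{[5-(benzyloxy)-7-methoxy-2-(4-methoxyphenyl)-4-oxo-4H-chromen-8-yl]oxy}benzaldehyde
Conditions: BnBr, K2CO3, DMF, 70 °C
Reagents that add atoms: benzyl bromide, BrCc1ccccc1
Why: Williamson etherification of the chelated 5-hydroxyl, which needs heat but meets no competing nucleophile; benzyl is chosen over methyl so that all masked phenols fall together at the end and no methyl ether ever has to be cleaved.

**Step 4**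
Reactants: 6 4-{[5-(benzyloxy)-7-methoxy-2-(4-methoxyphenyl)-4-oxo-4H-chromen-8-yl]oxy}benzaldehyde
Product: 7 5-(benzyloxy)-8-(4-ethynylphenoxy)-7-methoxy-2-(4-methoxyphenyl)-4H-chromen-4-one
Conditions: dimethyl (1-diazo-2-oxopropyl)phosphonate, K2CO3, MeOH–THF, 0 °C to rt
Reagents that add atoms: dimethyl (1-diazo-2-oxopropyl)phosphonate, CC(=O)C(=[N+]=[N-])P(=O)(OC)OC
Why: Ohira–Bestmann variant of the Seyferth–Gilbert homologation; methanolysis releases the diazomethylphosphonate anion, which olefinates the aldehyde, and loss of N2 with 1,2-hydride shift gives the terminal alkyne, while the vinylogous ester carbonyl of the flavone is too unreactive to compete.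

**Step 5**
Reactants: 7 5-(benzyloxy)-8-(4-ethynylphenoxy)-7-methoxy-2-(4-methoxyphenyl)-4H-chromen-4-one
Product: 8 3-(4-{[5-(benzyloxy)-7-methoxy-2-(4-methoxyphenyl)-4-oxo-4H-chromen-8-yl]oxy}phenyl)prop-2-ynoic acid
Conditions: AgI (2 mol %), Cs2CO3, CO2 (1 atm), DMF, 50 °C; then 1 M HCl, 0 °C
Reagents that add atoms: carbon dioxide, O=C=O
Why: Silver-catalysed C–H carboxylation of a terminal alkyne; the silver acetylide formed with carbonate inserts CO2 and the cesium propiolate is acidified cold, so no organolithium ever meets the flavone carbonyl.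

**Step 6**
Reactants: 9 3,5-bis(benzyloxy)phenol
Product: 10 3,5-bis(benzyloxy)phenyl N-(propan-2-yl)carbamate
Conditions: i-PrNCO, Et3N (cat.), CH2Cl2, rt
Reagents that add atoms: isopropyl isocyanate, CC(C)N=C=O
Why: Amine-catalysed addition of the phenol to the isocyanate gives the secondary carbamate, which serves both as the directing group for metalation and as a base-removable mask of the phenol.

**Step 7**
Reactants: 10 3,5-bis(benzyloxy)phenyl N-(propan-2-yl)carbamate
Product: 14 3,5-bis(benzyloxy)-2-(trimethylsilyl)phenyl N-(propan-2-yl)carbamate, via N-silyl carbamate 11 (not isolated), via ortho-lithiated N-silyl carbamate 12 (not isolated), via N,C-disilyl carbamate 13 (not isolated)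
Conditions: TMSOTf, TMEDA, Et2O, 0 °C to rt; n-BuLi, TMEDA, −78 °C; TMSCl, −78 °C to rt; aq NaHSO4
Reagents that add atoms: chlorotrimethylsilane, C[Si](C)(C)Cl
Why: Directed ortho-metalation; N-silylation by TMSOTf blocks the NH and the anionic Fries shift, n-BuLi/TMEDA removes the proton flanked by the carbamate and one benzyloxy group (the carbamate outranks the ethers, so the carbon between the two benzyloxy groups is left alone), TMSCl traps the aryllithium, and the N–Si bond is hydrolysed on work-up.

**Step 8**
Reactants: 14 3,5-bis(benzyloxy)-2-(trimethylsilyl)phenyl N-(propan-2-yl)carbamate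
Product: 16 3,5-bis(benzyloxy)-2-(trimethylsilyl)phenyl trifluoromethanesulfonate, via 2-silylphenol 15 (not isolated)
Conditions: DBU, Et2NH, MeCN, 40 °C; then PhNTf2, rt
Reagents that add atoms: N-phenylbis(trifluoromethanesulfonimide), O=S(=O)(N(c1ccccc1)S(=O)(=O)C(F)(F)F)C(F)(F)F
Why: Base-induced elimination of the secondary carbamate releases isopropyl isocyanate, which Et2NH traps as a urea, and the phenoxide is triflated in the same flask; the aryl–silicon bond sees neither fluoride nor acid.

**Step 9**
Reactants: 8 3-(4-{[5-(benzyloxy)-7-methoxy-2-(4-methoxyphenyl)-4-oxo-4H-chromen-8-yl]oxy}phenyl)prop-2-ynoic acid; 16 3,5-bis(benzyloxy)-2-(trimethylsilyl)phenyl trifluoromethanesulfonate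
Product: 18 5-(benzyloxy)-8-(4-{3-[2,4-bis(benzyloxy)-6-hydroxyphenyl]-3-oxoprop-1-yn-1-yl}phenoxy)-7-methoxy-2-(4-methoxyphenyl)-4H-chromen-4-one, via aryne 17 (not isolated)
Conditions: CsF (4 equiv), THF (dilute), 125 °C, sealed tube
Reagents that add atoms: none
Why: Fluoride attacks silicon of 16 and triflate leaves, giving aryne 17; the cesium carboxylate of 8 adds through oxygen to the aryne carbon that carried the triflate, which puts the aryl anion on the carbon that carried silicon, next to a benzyloxy group. That anion attacks the neighbouring ester carbonyl to a four-membered benzoxetene alkoxide, whose C–O fragmentation releases the ortho-acyl phenoxide, so C8a–O1 and C4a–C4 of unit 2 form in one operation and work-up gives 18. The closest known reaction type is the fluoride-induced insertion of arynes into the C–O bond of carboxylic acids to give ortho-hydroxyaryl ketones, known for arylpropiolic acids and for 3-alkoxyarynes. No ring is closed and no stereocentre is formed. The regioselectivity needed is oxygen addition at the aryne terminus remote from the flanking benzyloxy group; the inductive pull of that single ortho oxygen and the distortion it causes make this terminus the electrophilic one, and the other benzyloxy group is meta to both termini and has no say. The chemoselectivity needed is acyl transfer faster than protonation of the aryl anion, which would stop at the aryl ester; excess CsF, high dilution and high temperature favour the intramolecular path, and 8 has no acidic hydrogen besides the carboxyl because its C5 hydroxyl is benzylated. The chelated phenoxide of 18 is a poor nucleophile, which limits a second arylation by 17. Some 18 may already close to 19 in the hot fluoride medium; that material is the product of step 10 and is carried along.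

**Step 10**
Reactants: 18 5-(benzyloxy)-8-(4-{3-[2,4-bis(benzyloxy)-6-hydroxyphenyl]-3-oxoprop-1-yn-1-yl}phenoxy)-7-methoxy-2-(4-methoxyphenyl)-4H-chromen-4-one
Product: 19 5-(benzyloxy)-8-{4-[5,7-bis(benzyloxy)-4-oxo-4H-chromen-2-yl]phenoxy}-7-methoxy-2-(4-methoxyphenyl)-4H-chromen-4-one
Conditions: DMAP (20 mol %), DMF, 40 °C
Reagents that add atoms: none
Why: Amine-catalysed 6-endo-dig oxa-Michael closure of an ortho-alkynoylphenol; DMAP adds to the ynone β-carbon, the phenoxide displaces it there by addition–elimination, so O1–C2 of ring F forms and the 5-exo path to the aurone is avoided.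

**Step 11**
Reactants: 19 5-(benzyloxy)-8-{4-[5,7-bis(benzyloxy)-4-oxo-4H-chromen-2-yl]phenoxy}-7-methoxy-2-(4-methoxyphenyl)-4H-chromen-4-one
Product: 20 8-[4-(5,7-dihydroxy-4-oxo-4H-chromen-2-yl)phenoxy]-5-hydroxy-7-methoxy-2-(4-methoxyphenyl)-4H-chromen-4-one (CNP0259871.0)
Conditions: BCl3, C6HMe5, CH2Cl2, −78 to −20 °C; then MeOH
Reagents that add atoms: none
Why: Lewis-acid debenzylation; BCl3 binds the three benzyl ether oxygens (two as chelates with a peri carbonyl) and each benzyl cation is passed to pentamethylbenzene in a Friedel–Crafts step so that it cannot C-benzylate ring D. The two aryl methyl ethers have no chelating neighbour and should survive with the diaryl ether, and the cold aprotic medium gives no opening for the Wessely–Moser isomerisation.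

## Compound list

1 | 5-hydroxy-7-methoxy-2-(4-methoxyphenyl)-4H-chromen-4-one | COc1ccc(-c2cc(=O)c3c(O)cc(OC)cc3o2)cc1 | starting material
2 | potassium 5-hydroxy-7-methoxy-2-(4-methoxyphenyl)-4-oxo-4H-chromen-8-yl sulfate | COc1ccc(-c2cc(=O)c3c(O)cc(OC)c(OS(=O)(=O)[O-])c3o2)cc1.[K+] | intermediate
3 | 5,8-dihydroxy-7-methoxy-2-(4-methoxyphenyl)-4H-chromen-4-one | COc1ccc(-c2cc(=O)c3c(O)cc(OC)c(O)c3o2)cc1 | intermediate
4 | 4-fluorobenzaldehyde | O=Cc1ccc(F)cc1 | starting material
5 | 4-{[5-hydroxy-7-methoxy-2-(4-methoxyphenyl)-4-oxo-4H-chromen-8-yl]oxy}benzaldehyde | COc1ccc(-c2cc(=O)c3c(O)cc(OC)c(Oc4ccc(C=O)cc4)c3o2)cc1 | intermediate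
6 | 4-{[5-(benzyloxy)-7-methoxy-2-(4-methoxyphenyl)-4-oxo-4H-chromen-8-yl]oxy}benzaldehyde | COc1ccc(-c2cc(=O)c3c(OCc4ccccc4)cc(OC)c(Oc4ccc(C=O)cc4)c3o2)cc1 | intermediate
7 | 5-(benzyloxy)-8-(4-ethynylphenoxy)-7-methoxy-2-(4-methoxyphenyl)-4H-chromen-4-one | COc1ccc(-c2cc(=O)c3c(OCc4ccccc4)cc(OC)c(Oc4ccc(C#C)cc4)c3o2)cc1 | intermediate
8 | 3-(4-{[5-(benzyloxy)-7-methoxy-2-(4-methoxyphenyl)-4-oxo-4H-chromen-8-yl]oxy}phenyl)prop-2-ynoic acid | COc1ccc(-c2cc(=O)c3c(OCc4ccccc4)cc(OC)c(Oc4ccc(C#CC(=O)O)cc4)c3o2)cc1 | intermediate
9 | 3,5-bis(benzyloxy)phenol | Oc1cc(OCc2ccccc2)cc(OCc2ccccc2)c1 | starting material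
10 | 3,5-bis(benzyloxy)phenyl N-(propan-2-yl)carbamate | CC(C)NC(=O)Oc1cc(OCc2ccccc2)cc(OCc2ccccc2)c1 | intermediate
11 | 3,5-bis(benzyloxy)phenyl N-(propan-2-yl)-N-(trimethylsilyl)carbamate | CC(C)N(C(=O)Oc1cc(OCc2ccccc2)cc(OCc2ccccc2)c1)[Si](C)(C)C | intermediate
12 | [2,4-bis(benzyloxy)-6-{[(propan-2-yl)(trimethylsilyl)carbamoyl]oxy}phenyl]lithium | CC(C)N(C(=O)Oc1cc(OCc2ccccc2)cc(OCc2ccccc2)c1[Li])[Si](C)(C)C | intermediate
13 | 3,5-bis(benzyloxy)-2-(trimethylsilyl)phenyl N-(propan-2-yl)-N-(trimethylsilyl)carbamate | CC(C)N(C(=O)Oc1cc(OCc2ccccc2)cc(OCc2ccccc2)c1[Si](C)(C)C)[Si](C)(C)C | intermediate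
14 | 3,5-bis(benzyloxy)-2-(trimethylsilyl)phenyl N-(propan-2-yl)carbamate | CC(C)NC(=O)Oc1cc(OCc2ccccc2)cc(OCc2ccccc2)c1[Si](C)(C)C | intermediate
15 | 3,5-bis(benzyloxy)-2-(trimethylsilyl)phenol (present as its DBU-H phenoxide) | C[Si](C)(C)c1c(O)cc(OCc2ccccc2)cc1OCc1ccccc1 | intermediate
16 | 3,5-bis(benzyloxy)-2-(trimethylsilyl)phenyl trifluoromethanesulfonate | C[Si](C)(C)c1c(OCc2ccccc2)cc(OCc2ccccc2)cc1OS(=O)(=O)C(F)(F)F | intermediate
17 | 3,5-bis(benzyloxy)benzyne (1,2-didehydro-3,5-bis(benzyloxy)benzene) | C1(OCc2ccccc2)=CC(OCc2ccccc2)=CC#C1 | intermediate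
18 | 5-(benzyloxy)-8-(4-{3-[2,4-bis(benzyloxy)-6-hydroxyphenyl]-3-oxoprop-1-yn-1-yl}phenoxy)-7-methoxy-2-(4-methoxyphenyl)-4H-chromen-4-one | COc1ccc(-c2cc(=O)c3c(OCc4ccccc4)cc(OC)c(Oc4ccc(C#CC(=O)c5c(O)cc(OCc6ccccc6)cc5OCc5ccccc5)cc4)c3o2)cc1 | intermediate
19 | 5-(benzyloxy)-8-{4-[5,7-bis(benzyloxy)-4-oxo-4H-chromen-2-yl]phenoxy}-7-methoxy-2-(4-methoxyphenyl)-4H-chromen-4-one | COc1ccc(-c2cc(=O)c3c(OCc4ccccc4)cc(OC)c(Oc4ccc(-c5cc(=O)c6c(OCc7ccccc7)cc(OCc7ccccc7)cc6o5)cc4)c3o2)cc1 | intermediate
20 | 8-[4-(5,7-dihydroxy-4-oxo-4H-chromen-2-yl)phenoxy]-5-hydroxy-7-methoxy-2-(4-methoxyphenyl)-4H-chromen-4-one | COc1ccc(-c2cc(=O)c3c(O)cc(OC)c(Oc4ccc(-c5cc(=O)c6c(O)cc(O)cc6o5)cc4)c3o2)cc1 | target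

## Step count and least certain steps

Total step count: 11. Longest linear sequence: 8 steps (steps 1 to 5, then 9 to 11); the aryne branch is 3 steps (6 to 8).

**Step 9 (key step).** The most likely failure is proton capture by the aryl anion before it reaches the carbonyl, which ends in plain O-arylation. Other risks are conjugate addition of that anion to the alkyne, loss of CO2 from the cesium propiolate at 125 °C, and a second arylation of the product phenoxide.
Fallback, from 6 back to 19, by classical chemistry:
- Aldehyde 6 is oxidised (NaClO2, NaH2PO4, 2-methylbut-2-ene) to 4-{[5-(benzyloxy)-7-methoxy-2-(4-methoxyphenyl)-4-oxo-4H-chromen-8-yl]oxy}benzoic acid F1.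
- F1 is esterified (EDC, DMAP) with 1-[2,4-bis(benzyloxy)-6-hydroxyphenyl]ethan-1-one F2 to the aryl ester 2-acetyl-3,5-bis(benzyloxy)phenyl 4-{[5-(benzyloxy)-7-methoxy-2-(4-methoxyphenyl)-4-oxo-4H-chromen-8-yl]oxy}benzoate F3.
- Baker–Venkataraman rearrangement (KOH, pyridine, 50 °C) gives the 1,3-diketone 1-[2,4-bis(benzyloxy)-6-hydroxyphenyl]-3-(4-{[5-(benzyloxy)-7-methoxy-2-(4-methoxyphenyl)-4-oxo-4H-chromen-8-yl]oxy}phenyl)propane-1,3-dione F4.
- Cyclodehydration of F4 (TsOH, toluene, 80 °C) gives 19.

**Step 1.** Incomplete conversion and over-oxidation of the hydroquinone anion to quinone-derived material are likely, because the product is more easily oxidised than the starting phenol.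
Fallback, from 1 back to 6, bypassing 3 and 5:
- Flavone 1 is benzylated (BnBr, K2CO3, DMF) to 5-(benzyloxy)-7-methoxy-2-(4-methoxyphenyl)-4H-chromen-4-one F5.
- Electrophilic iodination (N-iodosuccinimide, DMF) gives 5-(benzyloxy)-8-iodo-7-methoxy-2-(4-methoxyphenyl)-4H-chromen-4-one F6; it should go to C8 once the C5 oxygen is alkylated.
- Miyaura borylation (B2pin2, PdCl2(dppf), KOAc, dioxane, 90 °C) gives the pinacol boronate 5-(benzyloxy)-7-methoxy-2-(4-methoxyphenyl)-8-(4,4,5,5-tetramethyl-1,3,2-dioxaborolan-2-yl)-4H-chromen-4-one F7.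
- Oxidation (NaBO3·4H2O, THF–water) gives 5-(benzyloxy)-8-hydroxy-7-methoxy-2-(4-methoxyphenyl)-4H-chromen-4-one F8.
- SNAr of F8 with 4 (K2CO3, DMF) gives 6.

**Step 5.** The carboxylation is reversible; the propiolate may lose CO2 again on warming or during acidification, or conversion may stall.
Fallback, from 7 back to 8: oxidative methoxycarbonylation of 7 (PdCl2 cat., CuCl2, NaOAc, CO 1 atm, MeOH–THF, rt) gives methyl 3-(4-{[5-(benzyloxy)-7-methoxy-2-(4-methoxyphenyl)-4-oxo-4H-chromen-8-yl]oxy}phenyl)prop-2-ynoate F9, which is saponified cold (LiOH, THF–water, 0 °C) to 8.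

**Step 7.** Deprotonation at a benzylic CH2 of a benzyl ether, followed by Wittig rearrangement, or an anionic Fries shift of the carbamate, can compete with ring lithiation.
Fallback, from 9 back to 16:
- Phenol 9 is brominated ortho to the hydroxyl (N-bromosuccinimide, i-Pr2NH cat., CH2Cl2, −78 °C) to 3,5-bis(benzyloxy)-2-bromophenol F10.
- Silylation with hexamethyldisilazane gives [3,5-bis(benzyloxy)-2-bromophenoxy]trimethylsilane F11.
- Bromine–lithium exchange (n-BuLi, THF, −78 °C) is much faster than benzylic deprotonation; it triggers the O-to-C silyl shift to the lithium salt of 15, which Tf2O converts into 16.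

## Further compounds

F1 | step 9 | 4-{[5-(benzyloxy)-7-methoxy-2-(4-methoxyphenyl)-4-oxo-4H-chromen-8-yl]oxy}benzoic acid | COc1ccc(-c2cc(=O)c3c(OCc4ccccc4)cc(OC)c(Oc4ccc(C(=O)O)cc4)c3o2)cc1
F2 | step 9 | 1-[2,4-bis(benzyloxy)-6-hydroxyphenyl]ethan-1-one | CC(=O)c1c(O)cc(OCc2ccccc2)cc1OCc1ccccc1
F3 | step 9 | 2-acetyl-3,5-bis(benzyloxy)phenyl 4-{[5-(benzyloxy)-7-methoxy-2-(4-methoxyphenyl)-4-oxo-4H-chromen-8-yl]oxy}benzoate | COc1ccc(-c2cc(=O)c3c(OCc4ccccc4)cc(OC)c(Oc4ccc(C(=O)Oc5cc(OCc6ccccc6)cc(OCc6ccccc6)c5C(C)=O)cc4)c3o2)cc1
F4 | step 9 | 1-[2,4-bis(benzyloxy)-6-hydroxyphenyl]-3-(4-{[5-(benzyloxy)-7-methoxy-2-(4-methoxyphenyl)-4-oxo-4H-chromen-8-yl]oxy}phenyl)propane-1,3-dione | COc1ccc(-c2cc(=O)c3c(OCc4ccccc4)cc(OC)c(Oc4ccc(C(=O)CC(=O)c5c(O)cc(OCc6ccccc6)cc5OCc5ccccc5)cc4)c3o2)cc1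
F5 | step 1 | 5-(benzyloxy)-7-methoxy-2-(4-methoxyphenyl)-4H-chromen-4-one | COc1ccc(-c2cc(=O)c3c(OCc4ccccc4)cc(OC)cc3o2)cc1
F6 | step 1 | 5-(benzyloxy)-8-iodo-7-methoxy-2-(4-methoxyphenyl)-4H-chromen-4-one | COc1ccc(-c2cc(=O)c3c(OCc4ccccc4)cc(OC)c(I)c3o2)cc1
F7 | step 1 | 5-(benzyloxy)-7-methoxy-2-(4-methoxyphenyl)-8-(4,4,5,5-tetramethyl-1,3,2-dioxaborolan-2-yl)-4H-chromen-4-one | COc1ccc(-c2cc(=O)c3c(OCc4ccccc4)cc(OC)c(B4OC(C)(C)C(C)(C)O4)c3o2)cc1
F8 | step 1 | 5-(benzyloxy)-8-hydroxy-7-methoxy-2-(4-methoxyphenyl)-4H-chromen-4-one | COc1ccc(-c2cc(=O)c3c(OCc4ccccc4)cc(OC)c(O)c3o2)cc1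
F9 | step 5 | methyl 3-(4-{[5-(benzyloxy)-7-methoxy-2-(4-methoxyphenyl)-4-oxo-4H-chromen-8-yl]oxy}phenyl)prop-2-ynoate | COc1ccc(-c2cc(=O)c3c(OCc4ccccc4)cc(OC)c(Oc4ccc(C#CC(=O)OC)cc4)c3o2)cc1
F10 | step 7 | 3,5-bis(benzyloxy)-2-bromophenol | Oc1cc(OCc2ccccc2)cc(OCc2ccccc2)c1Br
F11 | step 7 | [3,5-bis(benzyloxy)-2-bromophenoxy]trimethylsilane | C[Si](C)(C)Oc1cc(OCc2ccccc2)cc(OCc2ccccc2)c1Br
A1 | alternative 1 | 5,8-dihydroxy-7-methoxy-2-(4-methoxyphenyl)-4H-chromen-4-one | COc1ccc(-c2cc(=O)c3c(O)cc(OC)c(O)c3o2)cc1
A2 | alternative 1 | 4-hydroxy-3-methoxy-4-[6-(4-methoxyphenyl)-4-oxo-4H-pyran-2-yl]cyclobut-2-en-1-one (racemic) | COC1=CC(=O)C1(O)c1cc(=O)cc(-c2ccc(OC)cc2)o1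
A3 | alternative 2 | 8-{4-[5,7-bis(benzyloxy)-4-oxo-4H-chromen-2-yl]phenoxy}-5,7-dimethoxy-2-(4-methoxyphenyl)-4H-chromen-4-one | COc1ccc(-c2cc(=O)c3c(OC)cc(OC)c(Oc4ccc(-c5cc(=O)c6c(OCc7ccccc7)cc(OCc7ccccc7)cc6o5)cc4)c3o2)cc1
A4 | alternative 2 | (2E)-1-[3-(4-{(1E)-3-[2,4-bis(benzyloxy)-6-hydroxyphenyl]-3-oxoprop-1-en-1-yl}phenoxy)-2-hydroxy-4,6-dimethoxyphenyl]-3-(4-methoxyphenyl)prop-2-en-1-one | COc1ccc(/C=C/C(=O)c2c(O)c(Oc3ccc(/C=C/C(=O)c4c(O)cc(OCc5ccccc5)cc4OCc4ccccc4)cc3)c(OC)cc2OC)cc1
A5 | alternative 3 | methyl 4-[2-(benzyloxy)-4,6-dimethoxyphenoxy]benzoate | COC(=O)c1ccc(Oc2c(OC)cc(OC)cc2OCc2ccccc2)cc1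
A6 | alternative 3 | 1-(benzyloxy)-2-(ethynyloxy)-3,5-dimethoxybenzene | C#COc1c(OC)cc(OC)cc1OCc1ccccc1
A7 | alternative 3 | methyl 2-oxo-2H-pyran-5-carboxylate (methyl coumalate) | COC(=O)C1=COC(=O)C=C1
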